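How far does free monomer go in 5.0 h in a flask charged with as much transfer agent as pre-initiator?

in all of them: free monomer 0.20 M

| run | transfer agent | pre-initiator | remark | time |
|---|---|---|---|---|
| winter | 0.028 M | 20 mM | run made earlier |  |
| midnight | 0.044 M | 20 mM | run made earlier |  |
| spring | 0.020 M | 40 mM | run made earlier |  |
| flask | 0.0200 M | 20 mM |  | 5.0 h |

| run | time / h | monomer in chains / % | free monomer / % |
|---|---|---|---|
| winter | 0.167 | 3.5 | 96.5 |
| winter | 0.500 | 13.0 | 87.0 |
| winter | 0.833 | 16.1 | 83.4 |
| winter | 1.33 | 19.9 | 79.7 |
| winter | 2.00 | 21.1 | 78.8 |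
| winter | 2.50 | 21.0 | 80.4 |
| winter | 3.00 | 21.0 | 79.7 |
| midnight | 0.167 | 3.4 | 96.7 |
| midnight | 0.500 | 11.0 | 89.4 |
| midnight | 0.833 | 14.0 | 85.4 |
| midnight | 1.33 | 14.6 | 84.0 |
| midnight | 2.00 | 15.7 | 84.3 |
| midnight | 2.50 | 15.2 | 84.7 |
| midnight | 3.00 | 15.3 | 84.7 |
| spring | 0.250 | 11.9 | 87.9 |
| spring | 0.417 | 22.2 | 77.6 |
| spring | 0.833 | 38.5 | 61.1 |
| spring | 1.50 | 56.7 | 43.0 |
| spring | 3.00 | 79.7 | 21.2 |

(standard deviation of a reading: 0.5 percentage points)

1. average number of monomer units in a chain (chains begun, living or dead) at 5.0 h
2. part of the free monomer that has reacted at 5.0 h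

- the average divides the monomer in chains by the number of chains begun, living and dead together
- the earlier runs do not show the number of chains; that part of a forecast is a guess

The reckoning here assumes that each pre-initiator begins one chain and takes one monomer, and that each living end then grows until a transfer agent kills it. Growth and killing use the same living ends, so ln(free monomer) and ln(transfer agent) fall in a fixed proportion. Call this selectivity factor g: the fall in ln(free monomer) per fall in ln(transfer agent) after chains have begun.

On this reckoning, the agent in the winter and midnight runs falls from its charge to its charge minus the pre-initiator. Free monomer falls from its charge minus the pre-initiator to the plateau. This reads g as 0.104 and 0.100, so g is taken as 0.102.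

On this reckoning the spring run keeps a surplus of 20.0 mM living ends, and its late readings show free monomer falling at 0.471 h⁻¹. With g, this gives the killing rate. Taking agent and living ends in the flask as equal from the start, each removing the other, this reckoning has the agent fall by a factor F of 24.1. That gives a reacted part of the free monomer, c, of 35.0 % and, guessing one chain per pre-initiator, an average chain length, dp, of 3.50.

The forecast, higher, says dp 4.2 (2.6 to 5.6) and c 42 % (34 % to 52 %), “assuming killed chains don't restart”.

The flask gives dp 3.48 and c 34.8 %.

    living end + transfer agent → dead chain (kL = 0.0689 L mol⁻¹ s⁻¹)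
    pre-initiator → initiator (k = 0.00281 s⁻¹)
    free monomer + living end → monomer in chains + living end, rate k3*[living end]*[free monomer] (k = 0.00695 L mol⁻¹ s⁻¹)
    free monomer + initiator → living end + monomer in chains (k = 0.00637 L mol⁻¹ s⁻¹)

Living ends kill with a rate constant of 0.0689 L mol⁻¹ s⁻¹, ten times the 0.00695 L mol⁻¹ s⁻¹ with which they grow. At 5.00 h the flask holds 4.3 % of its charged transfer agent and 65 % of its charged free monomer. With g, that agent remainder gives 65.2 % of the charged free monomer. The neighbour flask charged with 0.080 M free monomer keeps 5.7 % of its agent, g gives 56.0 % of its charged free monomer, and that flask holds 55.2 %.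

Readings and results were generated by integration with made-up constants, and the scatter is random.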